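**Plan**
- Retrosynthesis: ring C is opened at O1–C2 (cyclodehydration) and C2–C3 (Baker–Venkataraman acyl shift), which gives ring-A hydroxy ketone 17 and ring-B acid 20.
- In 17 the C4–C4a and O1–C8a bonds are then cut together. C4a (carrying the acyl carbon) and C8a (carrying O1) are adjacent ring-A carbons lying between the C5 oxygen and the C8 prenyl group, so one C4a≡C8a aryne can accept both groups from 5-methylhex-4-enoic acid, whose chain already contains C4, C3 and the C3 prenyl group.
- Forward: ring A is elaborated from methyl 2,4,6-trihydroxybenzoate (C-diprenylation, 7-O-methylation, one MOM ether, decarboxylation) and converted into silylaryl triflate 13; the aryne insertion gives 17. Ring B is attached as an aryl ester and shifted to carbon. Ring C closes last, together with removal of all MOM groups.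
- Stereochemistry: the target has no stereocentre and its three prenyl double bonds carry two identical methyl groups, so nothing has to be controlled.

Key step: step 8

Remark: ring-A carbons carry their final flavone labels (C4a, C5–C8, C8a) from the start. Diketone 22 is drawn in the open diketo form, though it may rest as enol or as the ring-A hemiketal; its α-carbon is a labile, unassigned centre that disappears in step 13.

**Route**

Step 1
Reactants: 1 methyl 2,4,6-trihydroxybenzoate; 2 prenyl bromide (1-bromo-3-methylbut-2-ene)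
Product: 3 methyl 2,4,6-trihydroxy-3,5-bis(3-methylbut-2-enyl)benzoate
Conditions: 2 (2.2 equiv), NaOMe, MeOH, 0 °C → rt
Reagents that add atoms: none
Why: C-alkylation of the ambident phloroglucinol phenoxide in a protic medium (hydrogen bonding shields oxygen) should place prenyl groups on the only two free ring carbons, while the ester blocks the future C4a.

Step 2
Reactants: 3 methyl 2,4,6-trihydroxy-3,5-bis(3-methylbut-2-enyl)benzoate
Product: 4 methyl 2,6-dihydroxy-4-methoxy-3,5-bis(3-methylbut-2-enyl)benzoate
Conditions: Me3SiCHN2, i-Pr2NEt, MeCN/MeOH, 0 °C → rt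
Reagents that add atoms: (trimethylsilyl)diazomethane, C[Si](C)(C)C=[N+]=[N-]
Why: O-methylation with a diazoalkane should pick the 4-OH, the most acidic phenol and the only one not hydrogen-bonded to the ester, and it avoids the ring C-methylation that alkyl halide and base can cause.

Step 3
Reactants: 4 methyl 2,6-dihydroxy-4-methoxy-3,5-bis(3-methylbut-2-enyl)benzoate
Product: 5 methyl 2-hydroxy-4-methoxy-6-(methoxymethoxy)-3,5-bis(3-methylbut-2-enyl)benzoate
Conditions: MOMCl (1.2 equiv), i-Pr2NEt, CH2Cl2, 0 °C → rt
Reagents that add atoms: chloromethyl methyl ether, COCCl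
Why: MOM ether formation on a 2,6-dihydroxybenzoate should stop after one group, because the remaining phenol is then locked in a strong hydrogen bond to the ester carbonyl, so the symmetric diol is desymmetrised without a statistical step.

Step 4
Reactants: 5 methyl 2-hydroxy-4-methoxy-6-(methoxymethoxy)-3,5-bis(3-methylbut-2-enyl)benzoate
Product: 7 3-methoxy-5-(methoxymethoxy)-2,4-bis(3-methylbut-2-enyl)phenol, via carboxylic acid 6 (not isolated)
Conditions: KOH, DMSO/H2O, 100 °C; then AcOH to pH 5, 60 °C
Reagents that add atoms: none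
Why: Saponification followed by protodecarboxylation of the resulting 2-hydroxy-4,6-dialkoxybenzoic acid (ipso protonation is easy on this electron-rich ring) should free C4a at a pH that the MOM acetal and the prenyl groups tolerate.

Step 5
Reactants: 7 3-methoxy-5-(methoxymethoxy)-2,4-bis(3-methylbut-2-enyl)phenol
Product: 8 3-methoxy-5-(methoxymethoxy)-2,4-bis(3-methylbut-2-enyl)phenyl N-propan-2-ylcarbamate
Conditions: i-PrNCO, Et3N (cat.), CH2Cl2, rt
Reagents that add atoms: isopropyl isocyanate, CC(C)N=C=O
Why: Base-catalysed addition of the phenol to the isocyanate should give the N-monoalkyl carbamate, a strong ortho-director that can later be removed without acid.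

Step 6
Reactants: 8 3-methoxy-5-(methoxymethoxy)-2,4-bis(3-methylbut-2-enyl)phenyl N-propan-2-ylcarbamate
Product: 11 3-methoxy-5-(methoxymethoxy)-2,4-bis(3-methylbut-2-enyl)-6-(trimethylsilyl)phenyl N-propan-2-ylcarbamate, via N-silyl carbamate 9 (not isolated), via bis-silyl carbamate 10 (not isolated)
Conditions: Me3SiOTf (1.05 equiv), TMEDA, Et2O, 0 °C → rt; n-BuLi, TMEDA, −78 °C; Me3SiCl, −78 °C → rt; aq NH4Cl
Reagents that add atoms: chlorotrimethylsilane, C[Si](C)(C)Cl
Why: Directed ortho-metalation of the carbamate, N-silylated in the flask, should lithiate the single ring C–H at C4a, which lies between two cooperating directors (carbamate and MOM ether), and the silyl triflate is held at one equivalent so that it is consumed by the N–H and spares the acetal.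

Step 7
Reactants: 11 3-methoxy-5-(methoxymethoxy)-2,4-bis(3-methylbut-2-enyl)-6-(trimethylsilyl)phenyl N-propan-2-ylcarbamate
Product: 13 3-methoxy-5-(methoxymethoxy)-2,4-bis(3-methylbut-2-enyl)-6-(trimethylsilyl)phenyl trifluoromethanesulfonate, via silylphenol 12 (not isolated)
Conditions: Et2NH, DBU, MeCN, 40 °C; then PhNTf2, 40 °C
Reagents that add atoms: N-phenylbis(trifluoromethanesulfonimide), O=S(=O)(N(c1ccccc1)S(=O)(=O)C(F)(F)F)C(F)(F)F
Why: E1cB cleavage of the N-monoalkyl carbamate (the isocyanate is trapped as a urea) followed by triflation of the phenoxide in the same pot should give the aryne precursor under base-only conditions that leave the acid-labile aryl–silicon bond, the MOM ether and the prenyl groups alone.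

Step 8
Reactants: 13 3-methoxy-5-(methoxymethoxy)-2,4-bis(3-methylbut-2-enyl)-6-(trimethylsilyl)phenyl trifluoromethanesulfonate; 14 5-methylhex-4-enoic acid
Product: 17 1-[2-hydroxy-4-methoxy-6-(methoxymethoxy)-3,5-bis(3-methylbut-2-enyl)phenyl]-5-methylhex-4-en-1-one, via cesium carboxylate 15 (not isolated), via ring A aryne 16 (not isolated)
Conditions: 14 (1.5 equiv), CsF (5 equiv), THF (0.02 M), 125 °C, sealed tube
Reagents that add atoms: none
Why: Fluoride attacks silicon and triflate leaves to give aryne 16; carboxylate 15 adds through oxygen at C8a, and the aryl anion left at C4a attacks the carbonyl of the aryl ester just formed, passing through a four-membered benzoxetene alkoxide that opens to the C4a ketone and the C8a phenoxide. This is the fluoride-induced insertion of an aryne into the C–O bond of a carboxylic acid, an established way from silylaryl triflates to ortho-hydroxyaryl ketones, here used with the aryne as the limiting partner. It forms C8a–O1 and C4a–C4 in one operation, closes no ring and creates no stereocentre. The step needs regioselective addition to an unsymmetrical aryne: the inductively withdrawing C5 acetal oxygen makes the remote terminus C8a the electrophilic one and stabilises the charge developing at C4a, whereas the C8 prenyl group opposes this only through modest steric hindrance. It also needs the acyl shift to outrun proton capture by the aryl anion: excess CsF keeps the acid as carboxylate and sparingly soluble bifluoride, and hot, dilute THF favours the intramolecular path. The medium stays neutral to weakly basic, so the two prenyl groups and the MOM ether should survive, and no Lewis acid is ever applied to the ring.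

Step 9
Reactants: 18 2,4,5-trihydroxybenzaldehyde
Product: 19 2,4,5-tris(methoxymethoxy)benzaldehyde
Conditions: NaH, MOMCl, DMF, 0 °C → rt, under argon
Reagents that add atoms: chloromethyl methyl ether, COCCl
Why: Williamson-type acetalisation of the three phenoxides should protect all hydroxyls, the strong base being needed for the 2-OH that is hydrogen-bonded to the aldehyde.

Step 10
Reactants: 19 2,4,5-tris(methoxymethoxy)benzaldehyde
Product: 20 2,4,5-tris(methoxymethoxy)benzoic acid
Conditions: NaClO2, NaH2PO4, 2-methylbut-2-ene, t-BuOH/H2O, rt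
Reagents that add atoms: sodium chlorite, [Na+].[O-]Cl=O
Why: Pinnick oxidation at buffered pH should give the acid without touching the acetals, the alkene scavenger removing hypochlorous acid before it can chlorinate the electron-rich ring.

Step 11
Reactants: 17 1-[2-hydroxy-4-methoxy-6-(methoxymethoxy)-3,5-bis(3-methylbut-2-enyl)phenyl]-5-methylhex-4-en-1-one; 20 2,4,5-tris(methoxymethoxy)benzoic acid
Product: 21 5-methoxy-3-(methoxymethoxy)-2-(5-methylhex-4-enoyl)-4,6-bis(3-methylbut-2-enyl)phenyl 2,4,5-tris(methoxymethoxy)benzoate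
Conditions: EDC·HCl, DMAP, CH2Cl2, rt
Reagents that add atoms: none
Why: Steglich esterification should acylate the only free hydroxyl (C8a–OH) through the acylpyridinium, and it avoids an acid chloride whose hydrogen chloride would endanger the four acetals.

Step 12
Reactants: 21 5-methoxy-3-(methoxymethoxy)-2-(5-methylhex-4-enoyl)-4,6-bis(3-methylbut-2-enyl)phenyl 2,4,5-tris(methoxymethoxy)benzoate
Product: 22 1-[2-hydroxy-4-methoxy-6-(methoxymethoxy)-3,5-bis(3-methylbut-2-enyl)phenyl]-2-(3-methylbut-2-enyl)-3-[2,4,5-tris(methoxymethoxy)phenyl]propane-1,3-dione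
Conditions: LiN(SiMe3)2 (3 equiv), THF, −78 °C → rt; then AcOH
Reagents that add atoms: none
Why: Baker–Venkataraman rearrangement should form C2–C3, the ketone enolate (only one α-methylene exists) attacking the neighbouring aryl ester through a six-membered transition state, as is usual for α-alkyl aryl ketones on the way to 3-substituted flavones.

Step 13
Reactants: 22 1-[2-hydroxy-4-methoxy-6-(methoxymethoxy)-3,5-bis(3-methylbut-2-enyl)phenyl]-2-(3-methylbut-2-enyl)-3-[2,4,5-tris(methoxymethoxy)phenyl]propane-1,3-dione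
Product: 23 5-hydroxy-7-methoxy-3,6,8-tris(3-methylbut-2-enyl)-2-(2,4,5-trihydroxyphenyl)chromen-4-one
Conditions: 3 M aq HCl, MeOH (degassed), 50 °C, under argon
Reagents that add atoms: none
Why: Acid-catalysed cyclodehydration (the C8a phenol adds to the C2 carbonyl in a 6-exo-trig closure and water is lost) together with acetal hydrolysis of the four MOM ethers should give the flavone, because the ring-A phenol is free from the outset while the 2'-oxygen is still masked, ring A becomes symmetric once its acetal falls off so either of its phenols leads to the same product, and dilute methanolic HCl is the customary reagent for MOM removal beside prenyl groups.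

**Compound list**
1 | methyl 2,4,6-trihydroxybenzoate | COC(=O)c1c(O)cc(O)cc1O | starting material
2 | prenyl bromide (1-bromo-3-methylbut-2-ene) | CC(C)=CCBr | starting material
3 | methyl 2,4,6-trihydroxy-3,5-bis(3-methylbut-2-enyl)benzoate | COC(=O)c1c(O)c(CC=C(C)C)c(O)c(CC=C(C)C)c1O | intermediate
4 | methyl 2,6-dihydroxy-4-methoxy-3,5-bis(3-methylbut-2-enyl)benzoate | COC(=O)c1c(O)c(CC=C(C)C)c(OC)c(CC=C(C)C)c1O | intermediate
5 | methyl 2-hydroxy-4-methoxy-6-(methoxymethoxy)-3,5-bis(3-methylbut-2-enyl)benzoate | COC(=O)c1c(O)c(CC=C(C)C)c(OC)c(CC=C(C)C)c1OCOC | intermediate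
6 | 2-hydroxy-4-methoxy-6-(methoxymethoxy)-3,5-bis(3-methylbut-2-enyl)benzoic acid | OC(=O)c1c(O)c(CC=C(C)C)c(OC)c(CC=C(C)C)c1OCOC | intermediate
7 | 3-methoxy-5-(methoxymethoxy)-2,4-bis(3-methylbut-2-enyl)phenol | COc1c(CC=C(C)C)c(OCOC)cc(O)c1CC=C(C)C | intermediate
8 | 3-methoxy-5-(methoxymethoxy)-2,4-bis(3-methylbut-2-enyl)phenyl N-propan-2-ylcarbamate | COc1c(CC=C(C)C)c(OCOC)cc(OC(=O)NC(C)C)c1CC=C(C)C | intermediate
9 | 3-methoxy-5-(methoxymethoxy)-2,4-bis(3-methylbut-2-enyl)phenyl N-propan-2-yl-N-(trimethylsilyl)carbamate | COc1c(CC=C(C)C)c(OCOC)cc(OC(=O)N(C(C)C)[Si](C)(C)C)c1CC=C(C)C | intermediate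
10 | 3-methoxy-5-(methoxymethoxy)-2,4-bis(3-methylbut-2-enyl)-6-(trimethylsilyl)phenyl N-propan-2-yl-N-(trimethylsilyl)carbamate | COc1c(CC=C(C)C)c(OCOC)c([Si](C)(C)C)c(OC(=O)N(C(C)C)[Si](C)(C)C)c1CC=C(C)C | intermediate
11 | 3-methoxy-5-(methoxymethoxy)-2,4-bis(3-methylbut-2-enyl)-6-(trimethylsilyl)phenyl N-propan-2-ylcarbamate | COc1c(CC=C(C)C)c(OCOC)c([Si](C)(C)C)c(OC(=O)NC(C)C)c1CC=C(C)C | intermediate
12 | 3-methoxy-5-(methoxymethoxy)-2,4-bis(3-methylbut-2-enyl)-6-(trimethylsilyl)phenol | COc1c(CC=C(C)C)c(OCOC)c([Si](C)(C)C)c(O)c1CC=C(C)C | intermediate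
13 | 3-methoxy-5-(methoxymethoxy)-2,4-bis(3-methylbut-2-enyl)-6-(trimethylsilyl)phenyl trifluoromethanesulfonate | COc1c(CC=C(C)C)c(OCOC)c([Si](C)(C)C)c(OS(=O)(=O)C(F)(F)F)c1CC=C(C)C | intermediate
14 | 5-methylhex-4-enoic acid | CC(C)=CCCC(=O)O | starting material
15 | cesium 5-methylhex-4-enoate | CC(C)=CCCC(=O)[O-].[Cs+] | intermediate
16 | 5-methoxy-3-(methoxymethoxy)-4,6-bis(3-methylbut-2-enyl)benzyne (1,2-didehydrobenzene; triple bond C4a≡C8a) | COCOC1=C(CC=C(C)C)C(OC)=C(CC=C(C)C)C#C1 | intermediate
17 | 1-[2-hydroxy-4-methoxy-6-(methoxymethoxy)-3,5-bis(3-methylbut-2-enyl)phenyl]-5-methylhex-4-en-1-one | COc1c(CC=C(C)C)c(OCOC)c(C(=O)CCC=C(C)C)c(O)c1CC=C(C)C | intermediate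
18 | 2,4,5-trihydroxybenzaldehyde | O=Cc1cc(O)c(O)cc1O | starting material
19 | 2,4,5-tris(methoxymethoxy)benzaldehyde | COCOc1cc(OCOC)c(OCOC)cc1C=O | intermediate
20 | 2,4,5-tris(methoxymethoxy)benzoic acid | COCOc1cc(OCOC)c(OCOC)cc1C(=O)O | intermediate
21 | 5-methoxy-3-(methoxymethoxy)-2-(5-methylhex-4-enoyl)-4,6-bis(3-methylbut-2-enyl)phenyl 2,4,5-tris(methoxymethoxy)benzoate | COc1c(CC=C(C)C)c(OCOC)c(C(=O)CCC=C(C)C)c(OC(=O)c2cc(OCOC)c(OCOC)cc2OCOC)c1CC=C(C)C | intermediate
22 | 1-[2-hydroxy-4-methoxy-6-(methoxymethoxy)-3,5-bis(3-methylbut-2-enyl)phenyl]-2-(3-methylbut-2-enyl)-3-[2,4,5-tris(methoxymethoxy)phenyl]propane-1,3-dione | COc1c(CC=C(C)C)c(OCOC)c(C(=O)C(CC=C(C)C)C(=O)c2cc(OCOC)c(OCOC)cc2OCOC)c(O)c1CC=C(C)C | intermediate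
23 | 5-hydroxy-7-methoxy-3,6,8-tris(3-methylbut-2-enyl)-2-(2,4,5-trihydroxyphenyl)chromen-4-one | COc1c(CC=C(C)C)c(O)c2c(=O)c(CC=C(C)C)c(-c3cc(O)c(O)cc3O)oc2c1CC=C(C)C | target

**Step count**
Total steps: 13. Longest linear sequence: 11 steps (steps 1–8 and 11–13, from methyl 2,4,6-trihydroxybenzoate); the ring-B acid takes 2 steps (9 and 10) and joins at step 11.

**Steps most likely to fail**

Step 8. The carboxylate may add at the wrong aryne terminus because of the hindrance at C8a, or the aryl anion may capture a proton before the acyl shift, so that the aryne is used up without forming the C4a–C4 bond. The fallback sets out from carbamate 8 and returns at 17, and it uses only directed metalation chemistry. Acid 14 is converted with carbonyldiimidazole and MeNHOMe·HCl into N-methoxy-N,5-dimethylhex-4-enamide F1. Carbamate 8 is N-silylated and lithiated at C4a exactly as in step 6 (through 9), and the aryllithium is quenched with F1. Aqueous work-up then gives 5-methoxy-3-(methoxymethoxy)-2-(5-methylhex-4-enoyl)-4,6-bis(3-methylbut-2-enyl)phenyl N-propan-2-ylcarbamate F2. Treatment of F2 with Et2NH and DBU in MeCN removes the carbamate by the same E1cB path as in step 7 and should give 17.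

Step 1. Over-alkylation with loss of aromaticity (a second prenyl group entering at an already substituted carbon) and O-alkylation may erode the yield of the twofold C-prenylation. The fallback sets out from 1 and returns at 4, and it replaces phenoxide alkylation by cross-coupling. Selective 4-O-methylation of 1 with Me3SiCHN2 gives methyl 2,6-dihydroxy-4-methoxybenzoate F3. Iodination of both free ring positions with N-iodosuccinimide in MeCN gives methyl 2,6-dihydroxy-3,5-diiodo-4-methoxybenzoate F4. A twofold Stille coupling with tributyl(3-methylbut-2-enyl)stannane (Pd(PPh3)4, zerovalent palladium, DMF, 90 °C) should then deliver 4 with linear prenyl groups.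

Step 13. During the long acid exposure needed to hydrolyse four acetals, a ring-A phenol may add across the neighbouring prenyl double bond, and the free trihydroxyphenyl ring may oxidise in air. The fallback sets out from 17 and 18 and returns at 23, and it moves the ring-B protection to groups that come off without acid. Aldehyde 18 is allylated (allyl bromide, K2CO3, DMF) to 2,4,5-tris(prop-2-enoxy)benzaldehyde F5 and oxidised (NaClO2, NaH2PO4, 2-methylbut-2-ene) to 2,4,5-tris(prop-2-enoxy)benzoic acid F6. Acid F6 is coupled with 17 (EDC·HCl, DMAP) to 5-methoxy-3-(methoxymethoxy)-2-(5-methylhex-4-enoyl)-4,6-bis(3-methylbut-2-enyl)phenyl 2,4,5-tris(prop-2-enoxy)benzoate F7. Rearrangement with LiN(SiMe3)2 gives 1-[2-hydroxy-4-methoxy-6-(methoxymethoxy)-3,5-bis(3-methylbut-2-enyl)phenyl]-2-(3-methylbut-2-enyl)-3-[2,4,5-tris(prop-2-enoxy)phenyl]propane-1,3-dione F8. A brief treatment with catalytic TsOH in MeOH closes ring C and removes only the single carbonyl-adjacent C5 acetal, giving 5-hydroxy-7-methoxy-3,6,8-tris(3-methylbut-2-enyl)-2-[2,4,5-tris(prop-2-enoxy)phenyl]chromen-4-one F9. The three allyl ethers are finally removed with Pd(PPh3)4 (zerovalent palladium) and morpholine in degassed THF at rt to give 23.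

**Further compounds**
F1 | step 8 | N-methoxy-N,5-dimethylhex-4-enamide | CC(C)=CCCC(=O)N(C)OC
F2 | step 8 | 5-methoxy-3-(methoxymethoxy)-2-(5-methylhex-4-enoyl)-4,6-bis(3-methylbut-2-enyl)phenyl N-propan-2-ylcarbamate | COc1c(CC=C(C)C)c(OCOC)c(C(=O)CCC=C(C)C)c(OC(=O)NC(C)C)c1CC=C(C)C
F3 | step 1 | methyl 2,6-dihydroxy-4-methoxybenzoate | COC(=O)c1c(O)cc(OC)cc1O
F4 | step 1 | methyl 2,6-dihydroxy-3,5-diiodo-4-methoxybenzoate | COC(=O)c1c(O)c(I)c(OC)c(I)c1O
F5 | step 13 | 2,4,5-tris(prop-2-enoxy)benzaldehyde | C=CCOc1cc(OCC=C)c(OCC=C)cc1C=O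
F6 | step 13 | 2,4,5-tris(prop-2-enoxy)benzoic acid | C=CCOc1cc(OCC=C)c(OCC=C)cc1C(=O)O
F7 | step 13 | 5-methoxy-3-(methoxymethoxy)-2-(5-methylhex-4-enoyl)-4,6-bis(3-methylbut-2-enyl)phenyl 2,4,5-tris(prop-2-enoxy)benzoate | COc1c(CC=C(C)C)c(OCOC)c(C(=O)CCC=C(C)C)c(OC(=O)c2cc(OCC=C)c(OCC=C)cc2OCC=C)c1CC=C(C)C
F8 | step 13 | 1-[2-hydroxy-4-methoxy-6-(methoxymethoxy)-3,5-bis(3-methylbut-2-enyl)phenyl]-2-(3-methylbut-2-enyl)-3-[2,4,5-tris(prop-2-enoxy)phenyl]propane-1,3-dione | COc1c(CC=C(C)C)c(OCOC)c(C(=O)C(CC=C(C)C)C(=O)c2cc(OCC=C)c(OCC=C)cc2OCC=C)c(O)c1CC=C(C)C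
F9 | step 13 | 5-hydroxy-7-methoxy-3,6,8-tris(3-methylbut-2-enyl)-2-[2,4,5-tris(prop-2-enoxy)phenyl]chromen-4-one | COc1c(CC=C(C)C)c(O)c2c(=O)c(CC=C(C)C)c(-c3cc(OCC=C)c(OCC=C)cc3OCC=C)oc2c1CC=C(C)C
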